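Ring B (the propanoyl ring; C1' carries the bridging CH2) is cut at C2'–C3' and C5'–C6'. The segment C3'(CH3)–C4'(OH)–C5'(COEt) is the intact carbon chain of symmetric heptane-3,5-dione, and C2'–C1'–C6' is a 2-(arylmethyl)malonyl unit. A single [3+3] double C-acylation of the dione's bis-silyl dienol ether by the malonyl dichloride therefore builds the hexasubstituted phloroglucinol ring B and, with it, the unsymmetrical diarylmethane. The precursor is that dichloride carrying ring A (the butanoyl ring) fully substituted and as its tri-O-methyl ether, reached in five steps from 2,4,6-trimethoxytoluene; one demethylation finishes the synthesis.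

Key step: step 7

Remark: the target has no stereocentre and no configured double bond, so no stereocontrol is needed; ring B is numbered C1' (bridging CH2), C2' (OH), C3' (CH3), C4' (OH), C5' (propanoyl), C6' (OH), and dienol ether 10 is used as its mixture of double-bond isomers, all of which lead to the same aromatic ring.

Step 1
Reactants: 1 2,4,6-trimethoxytoluene; 2 butanoyl chloride
Product: 3 1-(2,4,6-trimethoxy-3-methylphenyl)butan-1-one
Conditions: 2 (1.1 equiv), Bi(OTf)3 (10 mol %), MeNO2, 50 °C
Reagents that add atoms: none
Why: Friedel–Crafts acylation, in which the two free positions of 1 are equivalent and each is activated by two ortho and one para methoxy group, so a mild triflate catalyst should give one monoketone while sparing the methyl ethers, the new acyl group then deactivating the ring towards a second acylation.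

Step 2
Reactants: 3 1-(2,4,6-trimethoxy-3-methylphenyl)butan-1-one
Product: 4 1-[3-(chloromethyl)-2,4,6-trimethoxy-5-methylphenyl]butan-1-one
Conditions: (CH2O)n, HCl (g), AcOH, 40 °C; crude product used at once
Reagents that add atoms: formaldehyde (as paraformaldehyde), C=O; hydrogen chloride, Cl
Why: Blanc chloromethylation, an electrophilic substitution by the formaldehyde–HCl electrophile that can enter only at the single free ring position (flanked by two methoxy groups, para to the third), and 4, having no free ring position, cannot condense with itself.

Step 3
Reactants: 4 1-[3-(chloromethyl)-2,4,6-trimethoxy-5-methylphenyl]butan-1-one; 5 dimethyl malonate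
Product: 6 dimethyl 2-[(3-butanoyl-2,4,6-trimethoxy-5-methylphenyl)methyl]propanedioate
Conditions: 5 (3 equiv), NaH (2.5 equiv), THF, 0 °C; then 4, 0 °C → rt
Reagents that add atoms: none
Why: Malonic ester alkylation of a very reactive electron-rich benzylic chloride by the soft malonate carbanion, with excess malonate suppressing double alkylation and the hindered aryl ketone left alone by this weak base.

Step 4
Reactants: 6 dimethyl 2-[(3-butanoyl-2,4,6-trimethoxy-5-methylphenyl)methyl]propanedioate
Product: 7 2-[(3-butanoyl-2,4,6-trimethoxy-5-methylphenyl)methyl]propanedioic acid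
Conditions: KOH, MeOH/H2O, 40 °C; then 1 M HCl, 0 °C
Reagents that add atoms: potassium hydroxide (aqueous), [K+].[OH-]
Why: Saponification of two unhindered methyl esters, to which the aryl ketone and the aryl methyl ethers are inert, with cold acidification avoiding decarboxylation of the malonic acid.

Step 5
Reactants: 7 2-[(3-butanoyl-2,4,6-trimethoxy-5-methylphenyl)methyl]propanedioic acid
Product: 8 2-[(3-butanoyl-2,4,6-trimethoxy-5-methylphenyl)methyl]propanedioyl dichloride
Conditions: (COCl)2 (3 equiv), DMF (cat.), CH2Cl2, 0 °C → rt; evaporated, used crude
Reagents that add atoms: oxalyl chloride, ClC(=O)C(=O)Cl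
Why: Acid chloride formation by oxalyl chloride with chloroiminium catalysis at room temperature, a standard way to monosubstituted malonyl dichlorides, in which ring A offers neither a free ring position nor a free OH and all coproducts are volatile.

Step 6
Reactants: 9 heptane-3,5-dione
Product: 10 3,5-bis(trimethylsilyloxy)hepta-2,4-diene
Conditions: Me3SiOTf (2.2 equiv), Et3N (2.5 equiv), Et2O, 0 °C → rt; ammonium salt phase removed, distilled
Reagents that add atoms: trimethylsilyl trifluoromethanesulfonate, C[Si](C)(C)OS(=O)(=O)C(F)(F)F
Why: Double O-silylation (soft enolisation) of a 1,3-diketone with Me3SiOTf/Et3N, the established route to 1,3-bis(silyloxy)-1,3-dienes, and the symmetry of 9 allows only one constitution.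

Step 7
Reactants: 8 2-[(3-butanoyl-2,4,6-trimethoxy-5-methylphenyl)methyl]propanedioyl dichloride; 10 3,5-bis(trimethylsilyloxy)hepta-2,4-diene
Product: 12 1-[2,4,6-trimethoxy-3-methyl-5-[(2,4,6-trihydroxy-3-methyl-5-propanoylphenyl)methyl]phenyl]butan-1-one, via open-chain monoacylated acyl chloride 11 (not isolated)
Conditions: 8 in CH2Cl2 (0.02 M), Me3SiOTf (0.2 equiv), −78 °C; 10 (1.1 equiv) added slowly; −78 → 0 °C; then 1 M HCl, THF, rt
Reagents that add atoms: none
Why: Proposed new method: the methyl-bearing terminal carbon of 10, its most nucleophilic site, should attack one acyl chloride of 8 with loss of Me3SiCl to give 11, whose remaining silyl enol ether carbon (the former central CH2 of the dione) then attacks the second acyl chloride intramolecularly, and the resulting cyclohexane-1,3,5-trione tautomerises to the aromatic triol. The closest known reaction types are the Effenberger cyclisation of silyl enol ethers with malonyl dichloride and the [3+3] cyclisations of 1,3-bis(silyloxy)-1,3-dienes with 1,3-dielectrophiles, but a 2-substituted malonyl dichloride has not been combined with a diketone-derived bis-silyl dienol ether. Ring B closes as a six-membered carbocycle in a 6-(enolexo)-exo-trig C-acylation, C2'–C3' being formed first and C5'–C6' second. No stereocentre is created, since the two enolisable sp3 centres of 11 disappear on aromatisation. The selectivity needed is closure through carbon, not through the enol oxygen (which would give a 4-hydroxy-2-pyranone); it should be secured by keeping the second nucleophile as a silyl enol ether carbon, by base-free Lewis-acidic conditions at low temperature with slow addition of 10, and by the aromatic sink, and any O-closed isomer should be convertible into the same ring by Mg(OMe)2-mediated ring opening and Claisen closure. The constitution is unambiguous because the malonyl unit is symmetric and the dione gives a single bis-dienol ether, while ring A, hexasubstituted and O-methylated, can be neither C- nor O-acylated.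

Step 8
Reactants: 12 1-[2,4,6-trimethoxy-3-methyl-5-[(2,4,6-trihydroxy-3-methyl-5-propanoylphenyl)methyl]phenyl]butan-1-one
Product: 13 1-[2,4,6-trihydroxy-3-methyl-5-[(2,4,6-trihydroxy-3-methyl-5-propanoylphenyl)methyl]phenyl]butan-1-one
Conditions: BBr3 (10 equiv), CH2Cl2, −78 → 0 °C; then H2O, 0 °C
Reagents that add atoms: none
Why: Lewis acid O-demethylation with BBr3, in which the two methoxy groups ortho to the butanoyl carbonyl are cleaved with chelation assistance and the third, twisted out of plane by its two ortho substituents, is a basic and readily complexed ether, while the ketones, the CH2 bridge and the borate-masked ring B phenols should persist at or below 0 °C.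

Compound list
1 | 2,4,6-trimethoxytoluene | COc1cc(OC)c(C)c(OC)c1 | starting material
2 | butanoyl chloride | CCCC(=O)Cl | starting material
3 | 1-(2,4,6-trimethoxy-3-methylphenyl)butan-1-one | CCCC(=O)c1c(OC)cc(OC)c(C)c1OC | intermediate
4 | 1-[3-(chloromethyl)-2,4,6-trimethoxy-5-methylphenyl]butan-1-one | CCCC(=O)c1c(OC)c(CCl)c(OC)c(C)c1OC | intermediate
5 | dimethyl malonate | COC(=O)CC(=O)OC | starting material
6 | dimethyl 2-[(3-butanoyl-2,4,6-trimethoxy-5-methylphenyl)methyl]propanedioate | CCCC(=O)c1c(OC)c(C)c(OC)c(CC(C(=O)OC)C(=O)OC)c1OC | intermediate
7 | 2-[(3-butanoyl-2,4,6-trimethoxy-5-methylphenyl)methyl]propanedioic acid | CCCC(=O)c1c(OC)c(C)c(OC)c(CC(C(=O)O)C(=O)O)c1OC | intermediate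
8 | 2-[(3-butanoyl-2,4,6-trimethoxy-5-methylphenyl)methyl]propanedioyl dichloride | CCCC(=O)c1c(OC)c(C)c(OC)c(CC(C(=O)Cl)C(=O)Cl)c1OC | intermediate
9 | heptane-3,5-dione | CCC(=O)CC(=O)CC | starting material
10 | 3,5-bis(trimethylsilyloxy)hepta-2,4-diene (drawn 2Z,4Z; used as the mixture of double-bond isomers) | C/C=C(\O[Si](C)(C)C)/C=C(/CC)O[Si](C)(C)C | intermediate
11 | 2-[(3-butanoyl-2,4,6-trimethoxy-5-methylphenyl)methyl]-4-methyl-3,5-dioxo-7-(trimethylsilyloxy)non-6-enoyl chloride (open-chain monoacylated acyl chloride; one silatropic form drawn; its two sp3 centres and enol geometry are undefined and are erased on aromatisation) | CCCC(=O)c1c(OC)c(C)c(OC)c(CC(C(=O)Cl)C(=O)C(C)C(=O)C=C(CC)O[Si](C)(C)C)c1OC | intermediate (not isolated)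
12 | 1-[2,4,6-trimethoxy-3-methyl-5-[(2,4,6-trihydroxy-3-methyl-5-propanoylphenyl)methyl]phenyl]butan-1-one | CCCC(=O)c1c(OC)c(C)c(OC)c(Cc2c(O)c(C)c(O)c(C(=O)CC)c2O)c1OC | intermediate
13 | 1-[2,4,6-trihydroxy-3-methyl-5-[(2,4,6-trihydroxy-3-methyl-5-propanoylphenyl)methyl]phenyl]butan-1-one (achiral) | CCCC(=O)c1c(O)c(C)c(O)c(Cc2c(O)c(C)c(O)c(C(=O)CC)c2O)c1O | target

Total step count: 8.
Longest linear sequence: 7 steps (steps 1, 2, 3, 4, 5, 7, 8 from compound 1); step 6 is a one-step branch from compound 9.

Steps most likely to fail

Step 7 (proposed new method). The open-chain intermediate may close through the enol oxygen instead of carbon, the dienol ether may be acylated twice intermolecularly, or an ortho methoxy group of ring A may lactonise onto an acyl chloride with loss of its methyl group. The fallback uses known chemistry and makes the bridge by C–C bond formation to a finished ring B instead of building ring B; it sets out from benzylic chloride 4, with a partner made from 1, and rejoins the route at 12. Compound 1 would be acylated with propanoyl chloride (Bi(OTf)3 cat., MeNO2) to 1-(2,4,6-trimethoxy-3-methylphenyl)propan-1-one F1, and BBr3 in CH2Cl2 would demethylate this to 1-(2,4,6-trihydroxy-3-methylphenyl)propan-1-one F2. Friedel–Crafts C-benzylation of F2 at its only free ring position with 4 (ZnCl2 cat., dioxane, rt, F2 in slight excess) should give 12, which then enters step 8 unchanged.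

Step 8. The hindered third methyl ether may be cleaved incompletely, or the strongly Lewis-acidic medium may cleave and re-form the CH2 bridge once both rings are electron-rich, scrambling the two halves. The fallback avoids demethylating a bridged compound; it sets out from ketone 3 and arrives directly at target 13. BBr3 would convert 3 into 1-(2,4,6-trihydroxy-3-methylphenyl)butan-1-one F3, and Mannich aminomethylation (aq. CH2O, Me2NH, EtOH, rt) at its only free ring position would give 1-[3-[(dimethylamino)methyl]-2,4,6-trihydroxy-5-methylphenyl]butan-1-one F4. Gentle heating of F4 in dioxane with F2 (the ring B monomer made from 1 as in the step 7 fallback) should expel dimethylamine to the transient ortho-quinone methide 2-butanoyl-3,5-dihydroxy-4-methyl-6-methylidenecyclohexa-2,4-dien-1-one F5. F2 should trap F5 at its free ring carbon, the known Mannich-base route to unsymmetrical methylene-bridged acylphloroglucinols, giving 13.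

Step 2. The benzylic chloride may alkylate unreacted 3 to a symmetrical diarylmethane, it may be solvolysed during handling, or formaldehyde may condense at the ketone α-carbon under acid. The fallback replaces chloromethylation and alkylation by formylation, condensation and reduction; it sets out from 3 and rejoins the route at 6, bypassing 4. Rieche formylation (Cl2CHOMe, SnCl4, CH2Cl2, −10 °C) would give 3-butanoyl-2,4,6-trimethoxy-5-methylbenzaldehyde F6. Knoevenagel condensation of F6 with dimethyl malonate 5 (piperidine, AcOH, toluene, reflux with water removal) would give dimethyl 2-[(3-butanoyl-2,4,6-trimethoxy-5-methylphenyl)methylidene]propanedioate F7. Hydrogenation of the electron-poor alkene (H2, Pd/C, EtOAc, rt), which should leave the hindered aryl ketone untouched, would give 6.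

Further compounds
F1 | step 7 | 1-(2,4,6-trimethoxy-3-methylphenyl)propan-1-one | CCC(=O)c1c(OC)cc(OC)c(C)c1OC
F2 | step 7 | 1-(2,4,6-trihydroxy-3-methylphenyl)propan-1-one | CCC(=O)c1c(O)cc(O)c(C)c1O
F3 | step 8 | 1-(2,4,6-trihydroxy-3-methylphenyl)butan-1-one | CCCC(=O)c1c(O)cc(O)c(C)c1O
F4 | step 8 | 1-[3-[(dimethylamino)methyl]-2,4,6-trihydroxy-5-methylphenyl]butan-1-one | CCCC(=O)c1c(O)c(C)c(O)c(CN(C)C)c1O
F5 | step 8 | 2-butanoyl-3,5-dihydroxy-4-methyl-6-methylidenecyclohexa-2,4-dien-1-one | C=C1C(=O)C(C(=O)CCC)=C(O)C(C)=C1O
F6 | step 2 | 3-butanoyl-2,4,6-trimethoxy-5-methylbenzaldehyde | CCCC(=O)c1c(OC)c(C)c(OC)c(C=O)c1OC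
F7 | step 2 | dimethyl 2-[(3-butanoyl-2,4,6-trimethoxy-5-methylphenyl)methylidene]propanedioate | CCCC(=O)c1c(OC)c(C)c(OC)c(C=C(C(=O)OC)C(=O)OC)c1OC
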